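**Plan**
1. Cuts: (i) the enol-ester bond between the quinone oxygen and C1 of the epoxyhexenoyl chain. (ii) The two ring C–C bonds that tie the pair (HO)C=C(Ar) to the two quinone carbonyl carbons. (iii) C2=C3 of the side chain and the epoxide C–O bonds.
2. Enabling feature: the ring atoms run C(=O)–C(Ar)=C(O)–C(=O)–C(Ar)=C(O). The first four are the carbon skeleton of an aryl-alkoxy-cyclobutenedione (squarate) and the last two are an aryl enol ether. A 4-alkenyl-4-hydroxycyclobutenone can therefore grow from four to six ring carbons and place its C=O and C–OH carbons para.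
3. Forward order: squaric acid → di-tert-butyl squarate → aryl/tert-butoxy dione 6. A β-alkoxyvinyllithium (two steps from an aldehyde) adds to 6. Thermal 4→6 ring expansion with Ag2O then gives the fully substituted quinone 18.
4. The two enolic oxygens come from different partners, so they leave the ring-forming step differently masked (tert-butyl from the squarate, TMSE from the enol ether). Acid frees one for acylation. Fluoride frees the other at the end, together with the phenols.
5. Stereochemistry: both epoxide centres (4S,5S) come from the Sharpless epoxidation of (E)-crotyl alcohol with L-(+)-tartrate, and the 2Z alkene from a Still–Gennari olefination. The carbinol centre and the alkene geometry of the ring precursor are erased on aromatisation.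

Key step: step 6

Remark: the atromentin core is C2-symmetric, so either enolic oxygen may carry the acyl group. Abbreviations: Ar = 4-(tert-butyldimethylsilyloxy)phenyl, TBS = tert-butyldimethylsilyl, TMSE = 2-(trimethylsilyl)ethyl.

**Step 1**
Reactants: 1 squaric acid (3,4-dihydroxycyclobut-3-ene-1,2-dione)
Product: 2 di-tert-butyl squarate (3,4-di-tert-butoxycyclobut-3-ene-1,2-dione)
Conditions: t-BuOC(=NH)CCl3 (slow addition, excess), CH2Cl2/cyclohexane, rt
Reagents that add atoms: tert-butyl 2,2,2-trichloroacetimidate, CC(C)(C)OC(=N)C(Cl)(Cl)Cl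
Why: Squaric acid is a vinylogous carboxylic acid that protonates the imidate itself, so both acidic OH groups should be O-tert-butylated by the usual trichloroacetimidate esterification without an added strong acid that the product would not stand.

**Step 2**
Reactants: 3 (4-bromophenoxy)(tert-butyl)dimethylsilane; 2 di-tert-butyl squarate
Product: 6 3-tert-butoxy-4-[4-(tert-butyldimethylsilyloxy)phenyl]cyclobut-3-ene-1,2-dione, via aryllithium 4 (not isolated), via lithium cyclobutenolate 5 (not isolated)
Conditions: 3, n-BuLi, THF, −78 °C; add to 2, THF, −78 °C; TFAA, −78 to 0 °C; aq. NaHCO3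
Reagents that add atoms: none
Why: Bromine–lithium exchange, 1,2-addition of the aryllithium to one squarate carbonyl and trifluoroacetylation of the alkoxide, whose ionisation is pushed by the vinylogous tert-butoxy group and ends with loss of isobutene, form the standard squarate-to-3-aryl-4-alkoxycyclobutenedione sequence.

**Step 3**
Reactants: 7 4-(tert-butyldimethylsilyloxy)benzaldehyde; 8 [2-(trimethylsilyl)ethoxymethyl]triphenylphosphonium chloride
Product: 10 tert-butyldimethyl(4-{2-[2-(trimethylsilyl)ethoxy]ethenyl}phenoxy)silane (E/Z mixture), via phosphorus ylide 9 (not isolated)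
Conditions: 8, NaHMDS, THF, 0 °C; then 7, 0 °C to rt
Reagents that add atoms: none
Why: This is a Wittig alkoxymethylenation of an aromatic aldehyde with a non-stabilised ylide, and the E/Z mixture does not matter because the geometry is reset in step 4 and erased in step 6.

**Step 4**
Reactants: 10 enol ether (E/Z mixture)
Product: 12 (Z)-[4-(1-bromo-2-[2-(trimethylsilyl)ethoxy]ethenyl)phenoxy](tert-butyl)dimethylsilane (Br and O cis), via dibromo ether 11 (not isolated)
Conditions: Br2, CH2Cl2, −78 °C; then Et3N, −78 °C to rt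
Reagents that add atoms: bromine, BrBr
Why: Bromine addition to the electron-rich enol ether and amine-induced loss of HBr through the oxocarbenium ion (removal of the benzylic proton) is the classical bromination–dehydrobromination route to β-bromo enol ethers, and the isomer with aryl trans to alkoxy (Br cis to O) should prevail for steric reasons.

**Step 5**
Reactants: 12 vinyl bromide; 6 aryl-tert-butoxy-cyclobutenedione
Product: 14 (±)-3-tert-butoxy-2-Ar-4-hydroxy-4-{(Z)-1-Ar-2-[2-(trimethylsilyl)ethoxy]ethenyl}cyclobut-2-en-1-one, via vinyllithium 13 (not isolated)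
Conditions: 12, t-BuLi (2 equiv), Et2O/THF, −78 °C; then 6, −78 °C; aq. NH4Cl
Reagents that add atoms: none
Why: Bromine–lithium exchange with retention gives a β-alkoxyvinyllithium held by O–Li chelation (Li cis to O, so anti elimination is closed) that adds 1,2 to the carbonyl next to C–OtBu, the other carbonyl being deactivated as a vinylogous ester, and the new carbinol centre is racemic and is lost in step 6.

**Step 6**
Reactants: 14 4-alkenyl-4-hydroxycyclobutenone
Product: 18 2,5-bis(Ar)-3-tert-butoxy-6-[2-(trimethylsilyl)ethoxy]-1,4-benzoquinone, via dienylketene 15 (not isolated), via cyclohexadienone 16 (not isolated), via hydroquinone 17 (not isolated)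
Conditions: degassed PhMe, 110 °C; cool to rt, then Ag2O, Na2SO4
Reagents that add atoms: none
Why: Heating opens the cyclobutenone by a conrotatory 4π electrocyclic reaction in which the C4 hydroxyl turns outward and the alkenyl group inward (torquoselectivity of donor substituents), so the ketene carbon of 15 lies next to the enol-ether terminus. A disrotatory 6π electrocyclisation joins the ketene carbon to the O-bearing vinyl carbon, closing the six-membered carbocycle from the four cyclobutenone carbons and the two alkenyl carbons, then dienone 16 tautomerises to hydroquinone 17, which Ag2O dehydrogenates to 18 in the same flask. The closest known reaction type is the Moore–Liebeskind ring expansion of 4-alkenyl-4-hydroxycyclobutenones to hydroquinones and quinones, including 3-tert-butoxy members used as latent hydroxyquinones. No stereocentre survives: the racemic carbinol carbon becomes a carbonyl carbon, and the sp3 carbon of 16 and the enol-ether geometry vanish on aromatisation, so all stereoisomers of 14 converge on one product. The selectivity needed is regiochemical (aryl groups para, the two enolic oxygens differently masked) and it is fixed by the connectivity of 14 set in step 5, not by the thermolysis. The tert-butyl, TMSE and aryl TBS groups should be inert to neutral toluene at reflux and to Ag2O.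

**Step 7**
Reactants: 18 tert-butoxy-TMSE-oxy-quinone
Product: 19 2,5-bis(Ar)-3-hydroxy-6-[2-(trimethylsilyl)ethoxy]-1,4-benzoquinone
Conditions: TFA (about 10 equiv), CH2Cl2, 0 °C, short contact; evaporate with PhMe
Reagents that add atoms: none
Why: A tert-butoxyquinone is a vinylogous tert-butyl ester that should lose isobutene by acid-catalysed E1 cleavage well before the primary TMSE vinylogous ester or the acid-stable aryl TBS ethers react.

**Step 8**
Reactants: 20 (E)-but-2-en-1-ol (crotyl alcohol)
Product: 21 [(2S,3S)-3-methyloxiran-2-yl]methanol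
Conditions: Ti(OiPr)4 (cat.), L-(+)-DIPT (cat.), t-BuOOH, 4 Å MS, CH2Cl2, −20 °C
Reagents that add atoms: tert-butyl hydroperoxide, CC(C)(C)OO
Why: In the Sharpless asymmetric epoxidation with L-(+)-tartrate the oxygen is delivered to the face of the E-allylic alcohol that gives the (2S,3S)-epoxy alcohol, the trans relation following from the E alkene, so both stereocentres of the target are set here.

**Step 9**
Reactants: 21 epoxy alcohol
Product: 22 (2R,3S)-3-methyloxirane-2-carbaldehyde
Conditions: TEMPO (cat.), PhI(OAc)2, CH2Cl2, 0 °C to rt; NaHCO3 wash, used as a dried solution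
Reagents that add atoms: none
Why: The TEMPO/PhI(OAc)2 oxidation of a primary alcohol stops at the aldehyde under nearly neutral conditions that leave the epoxide and its centres untouched (the C2 descriptor becomes R only through the priority rules).

**Step 10**
Reactants: 23 methyl bis(2,2,2-trifluoroethyl)phosphonoacetate; 22 epoxy aldehyde
Product: 25 methyl (2Z)-3-[(2S,3S)-3-methyloxiran-2-yl]prop-2-enoate, via potassium phosphonate 24 (not isolated)
Conditions: 23, KHMDS, 18-crown-6, THF, −78 °C; then 22, −78 °C
Reagents that add atoms: none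
Why: In the Still–Gennari olefination the electron-poor phosphonate with a dissociated potassium counter-ion eliminates under kinetic control and should give the Z-enoate, while the low temperature protects the α-epoxy aldehyde.

**Step 11**
Reactants: 25 Z-epoxy enoate
Product: 26 (2Z)-3-[(2S,3S)-3-methyloxiran-2-yl]prop-2-enoic acid [(2Z,4S,5S)-4,5-epoxyhex-2-enoic acid]
Conditions: LiOH, THF/H2O, 0 °C; aq. KHSO4 to about pH 4 at 0 °C, quick extraction, used at once
Reagents that add atoms: lithium hydroxide, [Li+].[OH-]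
Why: Saponification of the methyl ester (BAc2) at 0 °C, followed by cold acidification only to about pH 4 so that the Z-carboxyl group does not open the epoxide, should give the free acid with both centres and the Z alkene intact.

**Step 12**
Reactants: 26 epoxy acid; 19 hydroxyquinone
Product: 28 3,6-dioxo-2,5-bis(Ar)-4-[2-(trimethylsilyl)ethoxy]cyclohexa-1,4-dien-1-yl (2Z)-3-[(2S,3S)-3-methyloxiran-2-yl]prop-2-enoate, via mixed anhydride 27 (not isolated)
Conditions: 26, 2,4,6-Cl3C6H2COCl, Et3N, PhMe, 0 °C; then 19, Et3N, DMAP (cat.), −20 to 0 °C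
Reagents that add atoms: none
Why: In the Yamaguchi esterification the mixed anhydride is attacked at the less hindered enoyl carbonyl, and the only free OH of 19, an acidic and weakly nucleophilic enol, is acylated as its ammonium salt under DMAP catalysis at low temperature to limit Z/E isomerisation.

**Step 13**
Reactants: 28 fully protected monoester
Product: 29 target, 4-hydroxy-2,5-bis(4-hydroxyphenyl)-3,6-dioxocyclohexa-1,4-dien-1-yl (2Z)-3-[(2S,3S)-3-methyloxiran-2-yl]prop-2-enoate
Conditions: TBAF/AcOH (1:1, excess), THF, 0 °C to rt, high dilution; pH 4 buffer work-up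
Reagents that add atoms: none
Why: Fluoride attacks silicon, so the two aryl TBS ethers are cleaved directly and the TMSE group fragments with loss of ethene because the hydroxyquinone is a vinylogous carboxylate leaving group (as in the fluoride cleavage of TMSE esters), while acetic acid keeps the phenoxide level low so that the enol ester, the Z alkene and the epoxide should survive.

**Compound list**
1 | squaric acid | O=C1C(O)=C(O)C1=O | starting material
2 | di-tert-butyl squarate | CC(C)(C)OC1=C(OC(C)(C)C)C(=O)C1=O | intermediate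
3 | (4-bromophenoxy)(tert-butyl)dimethylsilane | CC(C)(C)[Si](C)(C)Oc1ccc(Br)cc1 | starting material
4 | 4-(tert-butyldimethylsilyloxy)phenyllithium | [Li]c1ccc(O[Si](C)(C)C(C)(C)C)cc1 | intermediate
5 | lithium 1-Ar-2,3-di-tert-butoxy-4-oxocyclobut-2-en-1-olate (racemic) | [Li+].[O-]C1(c2ccc(O[Si](C)(C)C(C)(C)C)cc2)C(OC(C)(C)C)=C(OC(C)(C)C)C1=O | intermediate
6 | 3-tert-butoxy-4-Ar-cyclobut-3-ene-1,2-dione | CC(C)(C)OC1=C(c2ccc(O[Si](C)(C)C(C)(C)C)cc2)C(=O)C1=O | intermediate
7 | 4-(tert-butyldimethylsilyloxy)benzaldehyde | O=Cc1ccc(O[Si](C)(C)C(C)(C)C)cc1 | starting material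
8 | [2-(trimethylsilyl)ethoxymethyl]triphenylphosphonium chloride | C[Si](C)(C)CCOC[P+](c1ccccc1)(c1ccccc1)c1ccccc1.[Cl-] | starting material
9 | [2-(trimethylsilyl)ethoxy]methylidene-triphenylphosphorane | C[Si](C)(C)CCOC=P(c1ccccc1)(c1ccccc1)c1ccccc1 | intermediate
10 | Ar–CH=CH–O-TMSE (E/Z mixture) | C[Si](C)(C)CCOC=Cc1ccc(O[Si](C)(C)C(C)(C)C)cc1 | intermediate
11 | Ar–CHBr–CHBr–O-TMSE (diastereomer mixture) | C[Si](C)(C)CCOC(Br)C(Br)c1ccc(O[Si](C)(C)C(C)(C)C)cc1 | intermediate
12 | (Z)-Ar–C(Br)=CH–O-TMSE (Br cis to O) | C[Si](C)(C)CCO/C=C(\Br)c1ccc(O[Si](C)(C)C(C)(C)C)cc1 | intermediate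
13 | Ar–C(Li)=CH–O-TMSE (Li cis to O) | C[Si](C)(C)CCO/C=C(\[Li])c1ccc(O[Si](C)(C)C(C)(C)C)cc1 | intermediate
14 | (±)-3-tert-butoxy-2-Ar-4-hydroxy-4-[(Z)-1-Ar-2-(TMSE-oxy)ethenyl]cyclobut-2-en-1-one | C[Si](C)(C)CCO/C=C(\C1(O)C(OC(C)(C)C)=C(c2ccc(O[Si](C)(C)C(C)(C)C)cc2)C1=O)c1ccc(O[Si](C)(C)C(C)(C)C)cc1 | intermediate
15 | dienylketene O=C=C(Ar)–C(OtBu)=C(OH)–C(Ar)=CH–O-TMSE | O=C=C(c1ccc(O[Si](C)(C)C(C)(C)C)cc1)/C(OC(C)(C)C)=C(O)\C(c1ccc(O[Si](C)(C)C(C)(C)C)cc1)=C/OCC[Si](C)(C)C | intermediate
16 | (±)-2,5-bis(Ar)-3-tert-butoxy-4-hydroxy-6-(TMSE-oxy)cyclohexa-2,4-dien-1-one | O=C1C(c2ccc(O[Si](C)(C)C(C)(C)C)cc2)=C(OC(C)(C)C)C(O)=C(c2ccc(O[Si](C)(C)C(C)(C)C)cc2)C1OCC[Si](C)(C)C | intermediate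
17 | 2,5-bis(Ar)-3-tert-butoxy-6-(TMSE-oxy)benzene-1,4-diol | Oc1c(-c2ccc(O[Si](C)(C)C(C)(C)C)cc2)c(OC(C)(C)C)c(O)c(-c2ccc(O[Si](C)(C)C(C)(C)C)cc2)c1OCC[Si](C)(C)C | intermediate
18 | 2,5-bis(Ar)-3-tert-butoxy-6-(TMSE-oxy)-1,4-benzoquinone | O=C1C(c2ccc(O[Si](C)(C)C(C)(C)C)cc2)=C(OC(C)(C)C)C(=O)C(c2ccc(O[Si](C)(C)C(C)(C)C)cc2)=C1OCC[Si](C)(C)C | intermediate
19 | 2,5-bis(Ar)-3-hydroxy-6-(TMSE-oxy)-1,4-benzoquinone | O=C1C(c2ccc(O[Si](C)(C)C(C)(C)C)cc2)=C(O)C(=O)C(c2ccc(O[Si](C)(C)C(C)(C)C)cc2)=C1OCC[Si](C)(C)C | intermediate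
20 | (E)-but-2-en-1-ol | C/C=C/CO | starting material
21 | [(2S,3S)-3-methyloxiran-2-yl]methanol | C[C@@H]1O[C@H]1CO | intermediate
22 | (2R,3S)-3-methyloxirane-2-carbaldehyde | C[C@@H]1O[C@H]1C=O | intermediate
23 | methyl bis(2,2,2-trifluoroethyl)phosphonoacetate | COC(=O)CP(=O)(OCC(F)(F)F)OCC(F)(F)F | starting material
24 | potassium salt of 23 (phosphonate carbanion) | [K+].COC(=O)[CH-]P(=O)(OCC(F)(F)F)OCC(F)(F)F | intermediate
25 | methyl (2Z,4S,5S)-4,5-epoxyhex-2-enoate | C[C@@H]1O[C@H]1/C=C\C(=O)OC | intermediate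
26 | (2Z,4S,5S)-4,5-epoxyhex-2-enoic acid | C[C@@H]1O[C@H]1/C=C\C(=O)O | intermediate
27 | (2Z,4S,5S)-4,5-epoxyhex-2-enoic 2,4,6-trichlorobenzoic anhydride | C[C@@H]1O[C@H]1/C=C\C(=O)OC(=O)c1c(Cl)cc(Cl)cc1Cl | intermediate
28 | bis-TBS, TMSE-protected monoester | C[C@@H]1O[C@H]1/C=C\C(=O)OC1=C(c2ccc(O[Si](C)(C)C(C)(C)C)cc2)C(=O)C(OCC[Si](C)(C)C)=C(c2ccc(O[Si](C)(C)C(C)(C)C)cc2)C1=O | intermediate
29 | atromentin mono-(2Z,4S,5S)-4,5-epoxyhex-2-enoate | C[C@@H]1O[C@H]1/C=C\C(=O)OC1=C(c2ccc(O)cc2)C(=O)C(O)=C(c2ccc(O)cc2)C1=O | target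

**Totals**
Total step count: 13.
Longest linear sequence: 7 steps (3, 4, 5, 6, 7, 12, 13 from 7; equally 1, 2, 5, 6, 7, 12, 13 from 1).

**Steps most likely to fail**

Step 13.
- The enol ester is a vinylogous anhydride, so liberated phenoxide or acetate may transfer or cleave the acyl group. Fragmentation of the TMSE group may also be too slow under buffered fluoride.
- The fallback sets out from 18 and gives up the orthogonal masking.
- Longer exposure of 18 to TFA at rt should remove the tert-butyl and the TMSE group and give 2,5-bis[4-(tert-butyldimethylsilyloxy)phenyl]-3,6-dihydroxy-1,4-benzoquinone F1.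
- One equivalent of mixed anhydride 27 (made from 26 as in step 12) should acylate one of the two equivalent enolic hydroxyls, since the first acylation lowers the nucleophilicity of the second. This gives the bis-TBS monoester with a free enolic hydroxyl F2.
- Only aryl silyl ethers then remain. Et3N·3HF in THF cleaves them under weakly acidic, non-nucleophilic conditions, and the route is rejoined at 29.

Step 5.
- The vinyllithium may lose alkoxide by β-elimination or lose its configuration before it meets the dione. Attack may also be slowed next to the bulky tert-butoxy group.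
- The fallback sets out from 10, 2 and 4 and reverses the order in which the two carbon groups enter the squarate.
- Enol ether 10 is deprotonated with t-BuLi at the oxygen-bearing vinyl carbon to give the 1-(TMSE-oxy)-2-arylvinyllithium F3, which has no β-leaving group.
- Addition of F3 to 2 and capping with TMSCl should give the 4-alkenyl-2,3-di-tert-butoxy-4-(trimethylsilyloxy)cyclobutenone F4.
- Aryllithium 4 then adds to the remaining carbonyl, and TFAA triggers ionisation with allylic transposition and loss of isobutene. This gives the regioisomeric 2-tert-butoxy-3-aryl-4-alkenyl-4-(trimethylsilyloxy)cyclobutenone F5.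
- The same thermal ring expansion should give the hydroquinone mono-TMS ether F6.
- PPTS/MeOH removes the TMS group of F6, and the route is rejoined at 17, which Ag2O oxidises to 18 as in step 6.

Step 12.
- The activated Z-enoyl unit may isomerise to E by reversible conjugate addition of DMAP. The poorly nucleophilic enol may also be acylated too slowly.
- The fallback sets out from 22 and 19 and installs the alkene geometry after the ester bond.
- Ohira–Bestmann homologation of 22 should give (2S,3S)-2-ethynyl-3-methyloxirane F7.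
- n-BuLi followed by CO2 gives (4S,5S)-4,5-epoxyhex-2-ynoic acid F8, which has no geometry to lose.
- DCC/DMAP coupling of F8 with 19 gives the corresponding quinonyl epoxyhexynoate F9.
- Lindlar semihydrogenation sets the Z alkene by syn addition, and any ring reduction is reversed by air on work-up. The route is rejoined at 28.

**Further compounds**
F1 | step 13 | 2,5-bis[4-(tert-butyldimethylsilyloxy)phenyl]-3,6-dihydroxy-1,4-benzoquinone | O=C1C(c2ccc(O[Si](C)(C)C(C)(C)C)cc2)=C(O)C(=O)C(c2ccc(O[Si](C)(C)C(C)(C)C)cc2)=C1O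
F2 | step 13 | bis-TBS monoester with a free enolic hydroxyl | C[C@@H]1O[C@H]1/C=C\C(=O)OC1=C(c2ccc(O[Si](C)(C)C(C)(C)C)cc2)C(=O)C(O)=C(c2ccc(O[Si](C)(C)C(C)(C)C)cc2)C1=O
F3 | step 5 | 1-(TMSE-oxy)-2-arylvinyllithium | C[Si](C)(C)CCOC([Li])=Cc1ccc(O[Si](C)(C)C(C)(C)C)cc1
F4 | step 5 | 4-alkenyl-2,3-di-tert-butoxy-4-(trimethylsilyloxy)cyclobutenone (racemic) | C[Si](C)(C)CCOC(=Cc1ccc(O[Si](C)(C)C(C)(C)C)cc1)C1(O[Si](C)(C)C)C(OC(C)(C)C)=C(OC(C)(C)C)C1=O
F5 | step 5 | 2-tert-butoxy-3-aryl-4-alkenyl-4-(trimethylsilyloxy)cyclobutenone (racemic) | O=C1C(OC(C)(C)C)=C(c2ccc(O[Si](C)(C)C(C)(C)C)cc2)C1(O[Si](C)(C)C)C(OCC[Si](C)(C)C)=Cc1ccc(O[Si](C)(C)C(C)(C)C)cc1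
F6 | step 5 | hydroquinone mono-TMS ether | Oc1c(OC(C)(C)C)c(-c2ccc(O[Si](C)(C)C(C)(C)C)cc2)c(O[Si](C)(C)C)c(OCC[Si](C)(C)C)c1-c1ccc(O[Si](C)(C)C(C)(C)C)cc1
F7 | step 12 | (2S,3S)-2-ethynyl-3-methyloxirane | C[C@@H]1O[C@H]1C#C
F8 | step 12 | (4S,5S)-4,5-epoxyhex-2-ynoic acid | C[C@@H]1O[C@H]1C#CC(=O)O
F9 | step 12 | quinonyl (4S,5S)-4,5-epoxyhex-2-ynoate | C[C@@H]1O[C@H]1C#CC(=O)OC1=C(c2ccc(O[Si](C)(C)C(C)(C)C)cc2)C(=O)C(OCC[Si](C)(C)C)=C(c2ccc(O[Si](C)(C)C(C)(C)C)cc2)C1=O
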